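**Plan**

1. Retrosynthetic cuts (isochromene numbering of the core): the C7–O ester and C5–Cl last; then the pyran O2–C3 bond (enol oxygen onto an aryl alkyne); then the carbocycle bond C6–C7; then C8a–C4a and C4a–C4 of an open-chain dienyne.
2. Forward: dibromoalkene 5 is alkynylated (C4a–C4) and, as boronate 7, coupled with iodoenaminone 11 (C8a–C4a). The linear keto-aldehyde 14 is closed to the carbocycle 15, the pyran ring follows (17), then C5 chlorination, acylation with acid 28 and release of the phenol.
3. Enabling feature: in the six-membered carbocycle, C7 is a tertiary carbinol bonded directly to the C6 ketone (an α-ketol). C6–C7 is therefore the bond formed when an aldehyde carbon (C6) adds as an acyl anion to a methyl ketone (C7). The other neighbour, C8, is a vinylogous-amide carbonyl in the precursor and stays passive.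
4. C1 is placed on C8a before this closure: a ring with unsubstituted C5 and C8a would have a mirror-symmetric dienolate through C7 and could not hold the configuration.
5. Stereochemistry: C7 from a chiral triazolium carbene catalyst acting on the achiral 14; C4′ from an Evans alkylation; the 2′E alkene from a stabilised Wittig reaction; the (Z) C4a=C5 geometry from a trans-selective Sonogashira coupling followed by stereoretentive borylation and Suzuki coupling.

Key step: step 12

Assumption: the (5aS,10bR) triazolium salt is taken to give the (R)-ketol 15, by analogy with related six-ring ketol closures; if a test run shows the opposite sense, the equally available (5aR,10bS) salt is used under the same conditions.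

Remark: the CIP descriptor of the carbinol carbon changes from R (15–17) to S (18, 30, 31) only because chlorine at C5 reverses the ranking of C6 and C8; the spatial arrangement is unchanged.

**Route**

Step 1
Reactants: 1 2-hydroxy-6-methylbenzaldehyde
Product: 2 2-(methoxymethoxy)-6-methylbenzaldehyde
Conditions: MOMCl, iPr2NEt, CH2Cl2, 0 °C → rt
Reagents that add atoms: chloromethyl methyl ether, COCCl
Why: O-alkylation of the phenol (Williamson type) masks the hydroxyl, which would otherwise close onto the later alkyne to a benzofuran.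

Step 2
Reactants: 2 2-(methoxymethoxy)-6-methylbenzaldehyde
Product: 3 2-ethynyl-1-(methoxymethoxy)-3-methylbenzene
Conditions: dimethyl (1-diazo-2-oxopropyl)phosphonate, K2CO3, MeOH, 0 °C → rt
Reagents that add atoms: dimethyl (1-diazo-2-oxopropyl)phosphonate, CC(=O)C(=[N+]=[N-])P(=O)(OC)OC
Why: Ohira–Bestmann (Seyferth–Gilbert) homologation should convert the hindered aryl aldehyde into the terminal alkyne under mild carbonate conditions.

Step 3
Reactants: 4 2-[(tert-butyldimethylsilyl)oxy]acetaldehyde
Product: 5 tert-butyl[(3,3-dibromoprop-2-en-1-yl)oxy]dimethylsilane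
Conditions: CBr4, PPh3, CH2Cl2, 0 °C
Reagents that add atoms: tetrabromomethane, BrC(Br)(Br)Br
Why: dibromo-olefination of the aldehyde (first stage of the Corey–Fuchs sequence) gives the 1,1-dibromoalkene that carries C4a, C5 and C6.

Step 4
Reactants: 5 tert-butyl[(3,3-dibromoprop-2-en-1-yl)oxy]dimethylsilane; 3 2-ethynyl-1-(methoxymethoxy)-3-methylbenzene
Product: 6 (Z)-bromoenyne, TBSOCH2–CH=C(Br)–C≡C–Ar with Br cis to CH2OTBS (Ar = 2-(methoxymethoxy)-6-methylphenyl)
Conditions: PdCl2(dppf) (cat.), CuI (cat.), iPr2NH, toluene, rt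
Reagents that add atoms: none
Why: Sonogashira coupling of a 1,1-dibromoalkene should occur at the bromide trans to the alkyl substituent, leaving the second bromide cis to CH2OTBS.

Step 5
Reactants: 6 (Z)-bromoenyne
Product: 7 (E)-alkenyl pinacol boronate, TBSOCH2–CH=C(Bpin)–C≡C–Ar with boron cis to CH2OTBS
Conditions: B2pin2, PdCl2(PPh3)2 (cat.), PPh3, KOPh, toluene, 50 °C
Reagents that add atoms: bis(pinacolato)diboron, CC1(C)OB(OC1(C)C)B1OC(C)(C)C(C)(C)O1
Why: Miyaura borylation of an alkenyl bromide proceeds with retention of alkene geometry and turns the second halide into the nucleophilic coupling partner.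

Step 6
Reactants: 8 3-hydroxybutan-2-one (racemic)
Product: 9 3-[(tert-butyldimethylsilyl)oxy]butan-2-one (racemic)
Conditions: TBSCl, imidazole, DMF, rt
Reagents that add atoms: tert-butyldimethylsilyl chloride, CC(C)(C)[Si](C)(C)Cl
Why: standard silylation of the secondary alcohol; this carbinol carbon later becomes the C7 ketone, so racemic material suffices.

Step 7
Reactants: 9 3-[(tert-butyldimethylsilyl)oxy]butan-2-one
Product: 10 (E)-4-[(tert-butyldimethylsilyl)oxy]-1-(dimethylamino)pent-1-en-3-one
Conditions: DMF-DMA, neat, 100 °C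
Reagents that add atoms: N,N-dimethylformamide dimethyl acetal, COC(OC)N(C)C
Why: enaminone condensation of the methyl ketone with the amide acetal installs C1; only the methyl group can condense because the other α-carbon is a methine.

Step 8
Reactants: 10 (E)-4-[(tert-butyldimethylsilyl)oxy]-1-(dimethylamino)pent-1-en-3-one
Product: 11 (Z)-4-[(tert-butyldimethylsilyl)oxy]-1-(dimethylamino)-2-iodopent-1-en-3-one
Conditions: NIS, CH2Cl2, 0 °C → rt
Reagents that add atoms: N-iodosuccinimide, O=C1CCC(=O)N1I
Why: electrophilic α-iodination at the nucleophilic α-carbon of the enaminone gives the α-iodo vinylogous amide needed as cross-coupling electrophile.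

Step 9
Reactants: 7 (E)-alkenyl pinacol boronate; 11 (Z)-α-iodoenaminone
Product: 12 (4E,5Z)-2,7-bis[(tert-butyldimethylsilyl)oxy]-4-[(dimethylamino)methylidene]-5-(arylethynyl)hept-5-en-3-one
Conditions: PdCl2(dppf) (cat.), K3PO4, DMF/H2O, 50 °C
Reagents that add atoms: none
Why: Suzuki–Miyaura coupling of the alkenyl boronate with the α-iodoenaminone should form the C8a–C4a bond with retention at both alkenes, placing C6 cis to C8a.

Step 10
Reactants: 12 bis-silyl ether
Product: 13 (4E,5Z)-4-[(dimethylamino)methylidene]-2,7-dihydroxy-5-(arylethynyl)hept-5-en-3-one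
Conditions: TBAF, AcOH (1:1), THF, 0 °C → rt
Reagents that add atoms: none
Why: buffered fluoride desilylation should cleave both silyl ethers without touching the MOM ether or the vinylogous amide.

Step 11
Reactants: 13 diol
Product: 14 (2Z,4E)-4-[(dimethylamino)methylidene]-3-(arylethynyl)-5,6-dioxohept-2-enal
Conditions: Dess–Martin periodinane, CH2Cl2, 0 °C → rt; used at once
Reagents that add atoms: none
Why: Dess–Martin oxidation should convert the allylic alcohol into the (Z)-enal and the α-hydroxy ketone into the 1,2-dione in one near-neutral operation.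

Step 12
Reactants: 14 (2Z,4E)-keto-aldehyde
Product: 15 (2R,6E)-6-[(dimethylamino)methylidene]-2-hydroxy-2-methyl-5-(arylethynyl)cyclohex-4-ene-1,3-dione
Conditions: (5aS,10bR)-2-mesityl-5a,10b-dihydro-4H,6H-indeno[2,1-b][1,2,4]triazolo[4,3-d][1,4]oxazin-2-ium chloride (15 mol %), iPr2NEt (15 mol %), toluene, 40 °C
Reagents that add atoms: none
Why: The triazolylidene adds to the C6 aldehyde and proton transfer gives the hydroxy-enamine (acyl-anion equivalent), whose C6 carbon attacks the C7 ketone of the 1,2-dione; collapse of the adduct releases the carbene and the tertiary α-ketol. The closest known reaction type is the enantioselective intramolecular crossed aldehyde–ketone benzoin cyclisation to six-membered tertiary α-ketols with aminoindanol-derived triazolium salts. The carbocycle C6–C5=C4a–C8a–C8–C7 closes in the 6-exo-trig mode. The only new stereocentre, C7, is set by the catalyst, whose indane wall differentiates the two faces of the C7 carbonyl of an achiral substrate. The step needs attack at C7 and not at C8, acyl-anion reactivity and not homoenolate or aldol reactivity, and a reactive geometry. These are secured by C8 being a vinylogous-amide carbonyl (and leading only to a five-membered ring), by the fully substituted β-carbon C4a and the absence of α-hydrogen on the enal, and by the (2Z) alkene that holds C6 next to C7.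

Step 13
Reactants: 15 (2R,6E)-ketol
Product: 17 (7R)-7-hydroxy-3-[2-(methoxymethoxy)-6-methylphenyl]-7-methyl-6H-isochromene-6,8(7H)-dione, via hydroxymethylidene dione 16 (not isolated)
Conditions: AcOH/H2O/THF (3:1:1), 40 °C; then KH2PO4/K2HPO4 buffer (pH 7.2), MeCN, rt
Reagents that add atoms: water, O
Why: hydrolysis of the doubly activated aminomethylidene group gives the formyl-type vinylogous acid, whose enol oxygen should add 6-endo to the alkyne conjugated with the C6 enone (oxa-Michael cycloisomerisation, as used for alkynyl formyl cyclohexadienones on the way to this ring system).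

Step 14
Reactants: 17 (7R)-7-hydroxy isochromenedione
Product: 18 (7S)-5-chloro-7-hydroxy-3-[2-(methoxymethoxy)-6-methylphenyl]-7-methyl-6H-isochromene-6,8(7H)-dione
Conditions: NCS, MeCN, 0 °C → rt
Reagents that add atoms: N-chlorosuccinimide, O=C1CCC(=O)N1Cl
Why: electrophilic chlorination should occur at C5, the terminus of the O2–C3=C4–C4a=C5 dienol ether, through a pyrylium-type σ-complex, as in known C5 halogenations of this ring system with N-halosuccinimides.

Step 15
Reactants: 19 (S)-4-benzyloxazolidin-2-one; 20 octanoyl chloride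
Product: 21 (S)-4-benzyl-3-octanoyloxazolidin-2-one
Conditions: Et3N, DMAP (cat.), CH2Cl2, 0 °C → rt
Reagents that add atoms: none
Why: N-acylation of the oxazolidinone auxiliary with the acid chloride.

Step 16
Reactants: 21 (S)-4-benzyl-3-octanoyloxazolidin-2-one
Product: 23 (S)-4-benzyl-3-[(S)-2-methyloctanoyl]oxazolidin-2-one, via sodium enolate 22 (not isolated)
Conditions: NaHMDS, THF, −78 °C; then MeI, −78 → −40 °C
Reagents that add atoms: iodomethane, CI
Why: Evans asymmetric alkylation: the chelated (Z)-sodium enolate should be methylated on the face opposite the benzyl group, setting the (S) centre that becomes C4′.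

Step 17
Reactants: 23 (S)-4-benzyl-3-[(S)-2-methyloctanoyl]oxazolidin-2-one
Product: 24 (S)-2-methyloctan-1-ol
Conditions: LiBH4, THF, 0 °C → rt
Reagents that add atoms: none
Why: reductive cleavage of the imide gives the primary alcohol without epimerisation and returns the auxiliary.

Step 18
Reactants: 24 (S)-2-methyloctan-1-ol; 25 ethyl 2-(triphenyl-λ5-phosphanylidene)propanoate
Product: 27 ethyl (2E,4S)-2,4-dimethyldec-2-enoate, via aldehyde 26 (not isolated)
Conditions: Dess–Martin periodinane, CH2Cl2, 0 °C → rt; then 25 added to the same flask, rt → 40 °C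
Reagents that add atoms: none
Why: one-pot Dess–Martin oxidation and Wittig olefination with the stabilised ylide should give the (E)-trisubstituted enoate and avoids isolating the epimerisable α-branched aldehyde.

Step 19
Reactants: 27 ethyl (2E,4S)-2,4-dimethyldec-2-enoate
Product: 28 (2E,4S)-2,4-dimethyldec-2-enoic acid
Conditions: LiOH, THF/MeOH/H2O, rt → 40 °C; then 1 M HCl
Reagents that add atoms: lithium hydroxide, [Li+].[OH-]
Why: saponification of the ethyl ester under conditions that should leave the alkene geometry and the γ-stereocentre untouched.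

Step 20
Reactants: 28 (2E,4S)-2,4-dimethyldec-2-enoic acid; 18 (7S)-5-chloro-7-hydroxy isochromenedione
Product: 30 (7S)-5-chloro-3-[2-(methoxymethoxy)-6-methylphenyl]-7-methyl-6,8-dioxo-7,8-dihydro-6H-isochromen-7-yl (2E,4S)-2,4-dimethyldec-2-enoate, via mixed anhydride 29 (not isolated)
Conditions: 28, 2,4,6-trichlorobenzoyl chloride, Et3N, THF, rt; then 18, DMAP, toluene, rt → 40 °C
Reagents that add atoms: none
Why: Yamaguchi esterification: the mixed anhydride with DMAP should acylate the hindered tertiary α-ketol, as in known acylations of 7-hydroxy-isochromenediones.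

Step 21
Reactants: 30 MOM-protected ester
Product: 31 (7S)-5-chloro-3-(2-hydroxy-6-methylphenyl)-7-methyl-6,8-dioxo-7,8-dihydro-6H-isochromen-7-yl (2E,4S)-2,4-dimethyldec-2-enoate
Conditions: TFA/CH2Cl2 (1:4), H2O (trace), 0 °C
Reagents that add atoms: none
Why: acid-catalysed hydrolysis of the MOM acetal frees the phenol; the tertiary ester, flanked by two carbonyl groups, should not ionise.

**Compound list**

1 | 2-hydroxy-6-methylbenzaldehyde | O=Cc1c(C)cccc1O | starting material
2 | 2-(methoxymethoxy)-6-methylbenzaldehyde | O=Cc1c(C)cccc1OCOC | intermediate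
3 | 2-ethynyl-1-(methoxymethoxy)-3-methylbenzene | C#Cc1c(C)cccc1OCOC | intermediate
4 | 2-[(tert-butyldimethylsilyl)oxy]acetaldehyde | O=CCO[Si](C)(C)C(C)(C)C | starting material
5 | tert-butyl[(3,3-dibromoprop-2-en-1-yl)oxy]dimethylsilane | BrC(Br)=CCO[Si](C)(C)C(C)(C)C | intermediate
6 | (Z)-{[3-bromo-5-[2-(methoxymethoxy)-6-methylphenyl]pent-2-en-4-yn-1-yl]oxy}(tert-butyl)dimethylsilane | CC(C)(C)[Si](C)(C)OC/C=C(\Br)C#Cc1c(C)cccc1OCOC | intermediate
7 | (E)-tert-butyl{[5-[2-(methoxymethoxy)-6-methylphenyl]-3-(4,4,5,5-tetramethyl-1,3,2-dioxaborolan-2-yl)pent-2-en-4-yn-1-yl]oxy}dimethylsilane | CC(C)(C)[Si](C)(C)OC/C=C(\B1OC(C)(C)C(C)(C)O1)C#Cc1c(C)cccc1OCOC | intermediate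
8 | 3-hydroxybutan-2-one (racemic) | CC(O)C(C)=O | starting material
9 | 3-[(tert-butyldimethylsilyl)oxy]butan-2-one (racemic) | CC(O[Si](C)(C)C(C)(C)C)C(C)=O | intermediate
10 | (E)-4-[(tert-butyldimethylsilyl)oxy]-1-(dimethylamino)pent-1-en-3-one (racemic) | CC(O[Si](C)(C)C(C)(C)C)C(=O)/C=C/N(C)C | intermediate
11 | (Z)-4-[(tert-butyldimethylsilyl)oxy]-1-(dimethylamino)-2-iodopent-1-en-3-one (racemic) | CC(O[Si](C)(C)C(C)(C)C)C(=O)/C(I)=C/N(C)C | intermediate
12 | (4E,5Z)-2,7-bis[(tert-butyldimethylsilyl)oxy]-4-[(dimethylamino)methylidene]-5-{[2-(methoxymethoxy)-6-methylphenyl]ethynyl}hept-5-en-3-one (racemic at C2) | CC(O[Si](C)(C)C(C)(C)C)C(=O)/C(=C/N(C)C)/C(C#Cc1c(C)cccc1OCOC)=C\CO[Si](C)(C)C(C)(C)C | intermediate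
13 | (4E,5Z)-4-[(dimethylamino)methylidene]-2,7-dihydroxy-5-{[2-(methoxymethoxy)-6-methylphenyl]ethynyl}hept-5-en-3-one (racemic at C2) | CC(O)C(=O)/C(=C/N(C)C)/C(C#Cc1c(C)cccc1OCOC)=C\CO | intermediate
14 | (2Z,4E)-4-[(dimethylamino)methylidene]-3-{[2-(methoxymethoxy)-6-methylphenyl]ethynyl}-5,6-dioxohept-2-enal | CC(=O)C(=O)/C(=C/N(C)C)/C(C#Cc1c(C)cccc1OCOC)=C\C=O | intermediate
15 | (2R,6E)-6-[(dimethylamino)methylidene]-2-hydroxy-2-methyl-5-{[2-(methoxymethoxy)-6-methylphenyl]ethynyl}cyclohex-4-ene-1,3-dione | O[C@@]1(C)C(=O)/C(=C/N(C)C)C(C#Cc2c(C)cccc2OCOC)=CC1=O | intermediate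
16 | (2R)-2-hydroxy-6-(hydroxymethylidene)-2-methyl-5-{[2-(methoxymethoxy)-6-methylphenyl]ethynyl}cyclohex-4-ene-1,3-dione (not isolated) | O[C@@]1(C)C(=O)C(=CO)C(C#Cc2c(C)cccc2OCOC)=CC1=O | intermediate
17 | (7R)-7-hydroxy-3-[2-(methoxymethoxy)-6-methylphenyl]-7-methyl-6H-isochromene-6,8(7H)-dione | O[C@@]1(C)C(=O)C2=COC(c3c(C)cccc3OCOC)=CC2=CC1=O | intermediate
18 | (7S)-5-chloro-7-hydroxy-3-[2-(methoxymethoxy)-6-methylphenyl]-7-methyl-6H-isochromene-6,8(7H)-dione | O[C@@]1(C)C(=O)C2=COC(c3c(C)cccc3OCOC)=CC2=C(Cl)C1=O | intermediate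
19 | (S)-4-benzyloxazolidin-2-one | O=C1N[C@@H](Cc2ccccc2)CO1 | starting material
20 | octanoyl chloride | CCCCCCCC(Cl)=O | starting material
21 | (S)-4-benzyl-3-octanoyloxazolidin-2-one | CCCCCCCC(=O)N1C(=O)OC[C@@H]1Cc1ccccc1 | intermediate
22 | sodium (Z)-enolate of 21 (not isolated) | CCCCCC/C=C(\[O-])N1C(=O)OC[C@@H]1Cc1ccccc1.[Na+] | intermediate
23 | (S)-4-benzyl-3-[(S)-2-methyloctanoyl]oxazolidin-2-one | CCCCCC[C@H](C)C(=O)N1C(=O)OC[C@@H]1Cc1ccccc1 | intermediate
24 | (S)-2-methyloctan-1-ol | CCCCCC[C@H](C)CO | intermediate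
25 | ethyl 2-(triphenyl-λ5-phosphanylidene)propanoate | CCOC(=O)C(C)=P(c1ccccc1)(c1ccccc1)c1ccccc1 | starting material
26 | (S)-2-methyloctanal (not isolated) | CCCCCC[C@H](C)C=O | intermediate
27 | ethyl (2E,4S)-2,4-dimethyldec-2-enoate | CCCCCC[C@H](C)/C=C(\C)C(=O)OCC | intermediate
28 | (2E,4S)-2,4-dimethyldec-2-enoic acid | CCCCCC[C@H](C)/C=C(\C)C(=O)O | intermediate
29 | (2E,4S)-2,4-dimethyldec-2-enoic 2,4,6-trichlorobenzoic anhydride (not isolated) | CCCCCC[C@H](C)/C=C(\C)C(=O)OC(=O)c1c(Cl)cc(Cl)cc1Cl | intermediate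
30 | (7S)-5-chloro-3-[2-(methoxymethoxy)-6-methylphenyl]-7-methyl-6,8-dioxo-7,8-dihydro-6H-isochromen-7-yl (2E,4S)-2,4-dimethyldec-2-enoate | CCCCCC[C@H](C)/C=C(\C)C(=O)O[C@@]1(C)C(=O)C2=COC(c3c(C)cccc3OCOC)=CC2=C(Cl)C1=O | intermediate
31 | (7S)-5-chloro-3-(2-hydroxy-6-methylphenyl)-7-methyl-6,8-dioxo-7,8-dihydro-6H-isochromen-7-yl (2E,4S)-2,4-dimethyldec-2-enoate | CCCCCC[C@H](C)/C=C(\C)C(=O)O[C@@]1(C)C(=O)C2=COC(c3c(C)cccc3O)=CC2=C(Cl)C1=O | target

**Step count and risks**

Total steps: 21. Longest linear sequence: 12 steps (steps 1, 2, 4, 5, 9, 10, 11, 12, 13, 14, 20, 21).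

Step 12. The carbene may add only slowly to the aldehyde, which is a vinylogous formamide, or be held reversibly at C1 or at the 1,2-dione; the dione could then decompose before ring closure, and the facial bias at the small methyl ketone may be weak. The fallback changes the order of ring formation and sets out from 14. Hydrolysis of the aminomethylidene group in aqueous acetic acid and 6-endo oxa-Michael closure onto the ynenal should give the pyran first, as (Z)-2-{6-[2-(methoxymethoxy)-6-methylphenyl]-3-(2-oxopropanoyl)-4H-pyran-4-ylidene}acetaldehyde F1. The same triazolium-catalysed benzoin closure is then run on this rigid, less donor-substituted bicyclic precursor, and the route is rejoined at 17.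

Step 9. Transmetalation between two α-branched, hindered sp2 partners may be slow, so that protodeboronation of 7 and deiodination of 11 take over. The fallback forms the C8a–C4a bond by enolate chemistry and sets out from 6 and 9. Palladium-catalysed α-alkenylation of the kinetic lithium enolate of 9 (LiHMDS, Pd2(dba)3, Q-Phos, THF) with bromide 6 should give the β,γ-unsaturated ketone (E)-2,7-bis[(tert-butyldimethylsilyl)oxy]-5-{[2-(methoxymethoxy)-6-methylphenyl]ethynyl}hept-5-en-3-one F2. Condensation of its doubly activated methylene with DMF-DMA then installs C1, and the route is rejoined at 12.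

Step 4. Site selectivity may be lost (double alkynylation), or base may eliminate HBr from 6 to give the 1,3-diyne. The fallback builds the haloenyne by hydroxyl-directed hydrometalation and sets out from 3. Bromination of the alkyne terminus (NBS, AgNO3) gives 2-(bromoethynyl)-1-(methoxymethoxy)-3-methylbenzene F3. Cadiot–Chodkiewicz coupling with propargyl alcohol (CuCl, NH2OH·HCl, EtNH2) gives 5-[2-(methoxymethoxy)-6-methylphenyl]penta-2,4-diyn-1-ol F4. Trans-hydroalumination with Red-Al followed by iodine gives (Z)-3-iodo-5-[2-(methoxymethoxy)-6-methylphenyl]pent-2-en-4-yn-1-ol F5. Silylation gives the iodide analogue of 6, (Z)-tert-butyl{[3-iodo-5-[2-(methoxymethoxy)-6-methylphenyl]pent-2-en-4-yn-1-yl]oxy}dimethylsilane F6, which is borylated as in step 5, and the route is rejoined at 7.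

Further compounds
F1 | step 12 | (Z)-2-{6-[2-(methoxymethoxy)-6-methylphenyl]-3-(2-oxopropanoyl)-4H-pyran-4-ylidene}acetaldehyde | O=C/C=C1/C=C(c2c(C)cccc2OCOC)OC=C1C(=O)C(C)=O
F2 | step 9 | (E)-2,7-bis[(tert-butyldimethylsilyl)oxy]-5-{[2-(methoxymethoxy)-6-methylphenyl]ethynyl}hept-5-en-3-one | CC(O[Si](C)(C)C(C)(C)C)C(=O)C/C(C#Cc1c(C)cccc1OCOC)=C\CO[Si](C)(C)C(C)(C)C
F3 | step 4 | 2-(bromoethynyl)-1-(methoxymethoxy)-3-methylbenzene | BrC#Cc1c(C)cccc1OCOC
F4 | step 4 | 5-[2-(methoxymethoxy)-6-methylphenyl]penta-2,4-diyn-1-ol | OCC#CC#Cc1c(C)cccc1OCOC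
F5 | step 4 | (Z)-3-iodo-5-[2-(methoxymethoxy)-6-methylphenyl]pent-2-en-4-yn-1-ol | OC/C=C(\I)C#Cc1c(C)cccc1OCOC
F6 | step 4 | (Z)-tert-butyl{[3-iodo-5-[2-(methoxymethoxy)-6-methylphenyl]pent-2-en-4-yn-1-yl]oxy}dimethylsilane | CC(C)(C)[Si](C)(C)OC/C=C(\I)C#Cc1c(C)cccc1OCOC
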